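**Strategy**

Gardenin D is disconnected at the C4–C4a bond of ring C, which is closed by intramolecular Friedel–Crafts acylation. The step exploits the fact that C4a is the only carbon of ring A that bears hydrogen instead of oxygen and that it sits ortho to O1 and to the C5 methoxy group and para to the C7 methoxy group, so a single, activated site is offered. In one operation the pyranone ring and the complete flavone skeleton are formed from (Z)-3-(3-isopropoxy-4-methoxyphenyl)-3-(2,3,4,5-tetramethoxyphenoxy)acrylic acid, itself assembled by conjugate addition of a phenol to an arylpropiolate. One BCl3 treatment then unmasks the C5 and C3' hydroxyl groups.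

Key step: step 7

Remark: the conjugate addition of step 5 is assumed to give mainly the Z ester; a minor E isomer need not be removed, because the push–pull alkene can equilibrate under the acid of step 7.

**Route**

Step 1
Reactants: 1 1,2,3,4-tetramethoxybenzene
Product: 4 2,3,4,5-tetramethoxyphenol, via aryllithium 2 (not isolated), via lithium aryltrimethoxyborate 3 (not isolated)
Conditions: n-BuLi, TMEDA, THF, 0 °C; B(OMe)3, −78 °C to rt; AcOH, 30% aq. H2O2, 0 °C to rt
Reagents that add atoms: hydrogen peroxide, OO (n-butyllithium, [Li]CCCC, and trimethyl borate, COB(OC)OC, leave atoms only in 2 and 3)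
Why: Directed ortho-metalation at one of the two equivalent ring C–H positions (each next to a methoxy group), borylation of the aryllithium and peroxide oxidation with 1,2-shift of the aryl group from boron to oxygen should deliver the phenol in one pot (lithiation–borylation–oxidation).

Step 2
Reactants: 5 isovanillin, 6 2-bromopropane
Product: 7 3-isopropoxy-4-methoxybenzaldehyde
Conditions: K2CO3, DMF, 70 °C
Reagents that add atoms: 2-bromopropane 6, CC(C)Br
Why: Williamson ether synthesis of the phenoxide with the secondary bromide; the isopropyl ether is chosen because it withstands n-BuLi, carbonate, hydroxide and cold acid and is cleaved in step 8 by the same reagent as the C5 methyl ether.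

Step 3
Reactants: 7 3-isopropoxy-4-methoxybenzaldehyde, 8 carbon tetrabromide
Product: 9 4-(2,2-dibromovinyl)-2-isopropoxy-1-methoxybenzene
Conditions: PPh3, CH2Cl2, 0 °C
Reagents that add atoms: carbon tetrabromide 8, BrC(Br)(Br)Br
Why: First stage of the Corey–Fuchs reaction, in which the ylide made from CBr4 and PPh3 converts the aldehyde into the 1,1-dibromoalkene by a Wittig olefination.

Step 4
Reactants: 9 4-(2,2-dibromovinyl)-2-isopropoxy-1-methoxybenzene, 10 ethyl chloroformate
Product: 12 ethyl 3-(3-isopropoxy-4-methoxyphenyl)prop-2-ynoate, via lithium arylacetylide 11 (not isolated)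
Conditions: n-BuLi (2.1 equiv), THF, −78 °C; then 10, −78 °C to rt
Reagents that add atoms: ethyl chloroformate 10, CCOC(=O)Cl (n-butyllithium, [Li]CCCC, leaves lithium only in 11)
Why: Second stage of the Corey–Fuchs reaction, in which bromine–lithium exchange, Fritsch–Buttenberg–Wiechell rearrangement and deprotonation give the lithium acetylide, which is C-acylated by the chloroformate at low temperature.

Step 5
Reactants: 4 2,3,4,5-tetramethoxyphenol, 12 ethyl 3-(3-isopropoxy-4-methoxyphenyl)prop-2-ynoate
Product: 13 ethyl (Z)-3-(3-isopropoxy-4-methoxyphenyl)-3-(2,3,4,5-tetramethoxyphenoxy)acrylate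
Conditions: Cs2CO3 (0.5 equiv), DMF, N2, 80 °C
Reagents that add atoms: none
Why: Base-mediated oxa-Michael addition of the phenoxide to the ynoate, with protonation of the allenolate anti to the new C–O bond, should place the aryloxy group cis to the ester (Z), which should also be the less crowded isomer because oxygen and not the aryl ring lies next to the ester.

Step 6
Reactants: 13 ethyl (Z)-3-(3-isopropoxy-4-methoxyphenyl)-3-(2,3,4,5-tetramethoxyphenoxy)acrylate
Product: 15 (Z)-3-(3-isopropoxy-4-methoxyphenyl)-3-(2,3,4,5-tetramethoxyphenoxy)acrylic acid, via lithium carboxylate 14 (not isolated)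
Conditions: LiOH·H2O, THF/MeOH/H2O, rt; then 1 M HCl, 0 °C, pH 3
Reagents that add atoms: lithium hydroxide, [Li+].[OH-]
Why: Saponification of the ester and cold acidification; the β-carbon of this vinylogous carbonate is a poor electrophile, so the aryl vinyl ether should survive hydroxide.

Step 7
Reactants: 15 (Z)-3-(3-isopropoxy-4-methoxyphenyl)-3-(2,3,4,5-tetramethoxyphenoxy)acrylic acid
Product: 17 2-(3-isopropoxy-4-methoxyphenyl)-5,6,7,8-tetramethoxy-4H-chromen-4-one, via mixed methanesulfonic anhydride 16 (not isolated)
Conditions: P2O5/CH3SO3H (1:10 w/w), 25 °C; then ice-water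
Reagents that add atoms: none
Why: P2O5 in CH3SO3H should turn the acid into mixed anhydride 16, which reacts as an acylium-type electrophile stabilised by the β-aryloxy oxygen, attacks C4a of the tetramethoxyphenoxy ring and gives the 4-pyranone after loss of the ring proton. The closest known reaction type is the intramolecular Friedel–Crafts acylation of 3-aryloxycinnamic acids to flavones. Ring C closes in a six-membered mode that is exo with respect to the acylium C≡O (6-exo-dig), the C4a–C8a arene bond becoming part of the new ring. No stereocenter is formed. The step needs site selectivity between ring A and ring B and survival of six aryl ethers: the Z alkene holds the acyl group beside the aryloxy ring, whose only C–H is ortho to O1 and to the C5 methoxy group and para to the C7 methoxy group, whereas ring B can be reached only from the E isomer and would give an indenone. The reaction is kept at 25 °C so that the isopropyl ether is not ionised, and any E acid can equilibrate through the ketene-like oxocarbenium form of the acyl cation.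

Step 8
Reactants: 17 2-(3-isopropoxy-4-methoxyphenyl)-5,6,7,8-tetramethoxy-4H-chromen-4-one
Product: 19 gardenin D, via bis(dichloroboryl) ether 18 (not isolated)
Conditions: BCl3 (3 equiv), CH2Cl2, −78 to 0 °C; then aq. HCl, rt
Reagents that add atoms: none
Why: Lewis-acid ether cleavage in which BCl3 bound to the C4 carbonyl forms a six-membered chelate with O5 that exposes only the peri methyl group to chloride, while the secondary isopropyl ether is cleaved far faster than the other aryl methyl ethers, so hydrolysis of boron ester 18 should release both hydroxyl groups.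

**Compound list**

1 | 1,2,3,4-tetramethoxybenzene | COc1ccc(OC)c(OC)c1OC | starting material
2 | 2,3,4,5-tetramethoxyphenyllithium | [Li]c1cc(OC)c(OC)c(OC)c1OC | intermediate
3 | lithium trimethoxy(2,3,4,5-tetramethoxyphenyl)borate | [Li+].CO[B-](OC)(OC)c1cc(OC)c(OC)c(OC)c1OC | intermediate
4 | 2,3,4,5-tetramethoxyphenol | COc1cc(O)c(OC)c(OC)c1OC | intermediate
5 | isovanillin (3-hydroxy-4-methoxybenzaldehyde) | COc1ccc(C=O)cc1O | starting material
6 | 2-bromopropane | CC(C)Br | starting material
7 | 3-isopropoxy-4-methoxybenzaldehyde | COc1ccc(C=O)cc1OC(C)C | intermediate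
8 | carbon tetrabromide | BrC(Br)(Br)Br | starting material
9 | 4-(2,2-dibromovinyl)-2-isopropoxy-1-methoxybenzene | COc1ccc(C=C(Br)Br)cc1OC(C)C | intermediate
10 | ethyl chloroformate | CCOC(=O)Cl | starting material
11 | lithium (3-isopropoxy-4-methoxyphenyl)acetylide | [Li]C#Cc1ccc(OC)c(OC(C)C)c1 | intermediate
12 | ethyl 3-(3-isopropoxy-4-methoxyphenyl)prop-2-ynoate | CCOC(=O)C#Cc1ccc(OC)c(OC(C)C)c1 | intermediate
13 | ethyl (Z)-3-(3-isopropoxy-4-methoxyphenyl)-3-(2,3,4,5-tetramethoxyphenoxy)acrylate (aryloxy group cis to the ester) | CCOC(=O)/C=C(\Oc1cc(OC)c(OC)c(OC)c1OC)c1ccc(OC)c(OC(C)C)c1 | intermediate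
14 | lithium (Z)-3-(3-isopropoxy-4-methoxyphenyl)-3-(2,3,4,5-tetramethoxyphenoxy)acrylate | [Li+].[O-]C(=O)/C=C(\Oc1cc(OC)c(OC)c(OC)c1OC)c1ccc(OC)c(OC(C)C)c1 | intermediate
15 | (Z)-3-(3-isopropoxy-4-methoxyphenyl)-3-(2,3,4,5-tetramethoxyphenoxy)acrylic acid | OC(=O)/C=C(\Oc1cc(OC)c(OC)c(OC)c1OC)c1ccc(OC)c(OC(C)C)c1 | intermediate
16 | mixed anhydride of acid 15 with methanesulfonic acid, Z alkene | CS(=O)(=O)OC(=O)/C=C(\Oc1cc(OC)c(OC)c(OC)c1OC)c1ccc(OC)c(OC(C)C)c1 | intermediate
17 | 2-(3-isopropoxy-4-methoxyphenyl)-5,6,7,8-tetramethoxy-4H-chromen-4-one (3'-O-isopropyl-5-O-methylgardenin D) | COc1ccc(-c2cc(=O)c3c(OC)c(OC)c(OC)c(OC)c3o2)cc1OC(C)C | intermediate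
18 | 5-(dichloroboryloxy)-2-[3-(dichloroboryloxy)-4-methoxyphenyl]-6,7,8-trimethoxy-4H-chromen-4-one | COc1ccc(-c2cc(=O)c3c(OB(Cl)Cl)c(OC)c(OC)c(OC)c3o2)cc1OB(Cl)Cl | intermediate
19 | gardenin D (5-hydroxy-2-(3-hydroxy-4-methoxyphenyl)-6,7,8-trimethoxy-4H-chromen-4-one) | COc1ccc(-c2cc(=O)c3c(O)c(OC)c(OC)c(OC)c3o2)cc1O | target

**Step count**

Total steps: 8. Longest linear sequence: 7 steps (isovanillin 5 to gardenin D 19 through steps 2, 3, 4, 5, 6, 7 and 8).

**Steps most likely to fail**

1. Step 7. The acyl cation is oxygen-stabilised and therefore a weak electrophile, so ring closure may be slower than acid-induced ionisation of the isopropyl ether or cleavage of the aryl vinyl ether, and material may be lost before the C4–C4a bond forms. The fallback closes ring C at O1–C2 instead. It sets out from phenol 4, which is C-acetylated at its single free ring position with AcOH and BF3·OEt2 at 80 °C (Friedel–Crafts acylation) to give 1-(2-hydroxy-3,4,5,6-tetramethoxyphenyl)ethanone F1. Claisen–Schmidt condensation of this ketone with aldehyde 7 (KOH, EtOH, rt) should give (E)-1-(2-hydroxy-3,4,5,6-tetramethoxyphenyl)-3-(3-isopropoxy-4-methoxyphenyl)prop-2-en-1-one F2. Oxidative cyclisation of the chalcone with catalytic I2 in DMSO at 120 °C comes back to the route at flavone 17.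

2. Step 5. A hindered and easily oxidised phenoxide has to add to an ynoate that is deactivated by a donor aryl group, so the addition may stall, the phenol may be consumed by oxidation, or the alkene geometry may erode. The fallback replaces the addition by a substitution at a vinyl halide. It sets out from ynoate 12, which is hydroiodinated with NaI in AcOH at 70 °C (anti addition of HI) to give ethyl (Z)-3-iodo-3-(3-isopropoxy-4-methoxyphenyl)acrylate F3. Ullmann-type C–O coupling of this iodide with phenol 4 (CuI, N,N-dimethylglycine, Cs2CO3, dioxane, 90 °C), which should retain the alkene geometry, comes back to the route at ester 13.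

3. Step 8. Dealkylation may not stop at the two intended ethers: once O5 is bound to boron the neighbouring C6 methoxy group, and on ring B the C4' methoxy group next to the new boron ester, can be cleaved in turn, or one of the two wanted cleavages may stay incomplete. The fallback separates the two events and uses a different mechanism for each. It sets out from flavone 17, whose peri methoxy group is hydrolysed with conc. HCl in EtOH at reflux (protonated pyranone carbonyl, chloride attack on the C5 methyl group, no Lewis acid near C6) to give 5-hydroxy-2-(3-isopropoxy-4-methoxyphenyl)-6,7,8-trimethoxy-4H-chromen-4-one F4. The isopropyl ether alone is then removed with a limited amount of BCl3 in CH2Cl2 at −78 to −20 °C, which comes back to the route at target 19.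

**Further compounds**

F1 | step 7 | 1-(2-hydroxy-3,4,5,6-tetramethoxyphenyl)ethanone | CC(=O)c1c(O)c(OC)c(OC)c(OC)c1OC
F2 | step 7 | (E)-1-(2-hydroxy-3,4,5,6-tetramethoxyphenyl)-3-(3-isopropoxy-4-methoxyphenyl)prop-2-en-1-one | COc1ccc(/C=C/C(=O)c2c(O)c(OC)c(OC)c(OC)c2OC)cc1OC(C)C
F3 | step 5 | ethyl (Z)-3-iodo-3-(3-isopropoxy-4-methoxyphenyl)acrylate | CCOC(=O)/C=C(\I)c1ccc(OC)c(OC(C)C)c1
F4 | step 8 | 5-hydroxy-2-(3-isopropoxy-4-methoxyphenyl)-6,7,8-trimethoxy-4H-chromen-4-one | COc1ccc(-c2cc(=O)c3c(O)c(OC)c(OC)c(OC)c3o2)cc1OC(C)C
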